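The earlier runs and the new flask are simulated for substances that don't exist, noise included.

The constants of the steps are hidden, so I read a single time scale from the runs.

| setting | ochre | amber | flask |
|---|---|---|---|
| starting material | 1 M | 1 M | 1.0 M |
| reagent in the second phase | 1.5 M | 1.5 M | 1.50 M |
| protic impurity | 0.050 M | 0.034 M | 0.0500 M |
| remark | the very flask that is asked about, followed so far | run made earlier |  |
| time |  |  | 12 h |
| volume of the second phase over the first |  |  | 1.0 |

ochre run (percent of the starting material charged)

| time / min | target / % |
|---|---|
| 5.00 | 0 |
| 8.00 | 1.5 |
| 10.0 | 0 |
| 15.0 | 1.8 |
| 25.0 | 0.4 |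
| 40.0 | 3.4 |
| 60.0 | 6.0 |

amber run (percent of the starting material charged)

| time / h | target / % |
|---|---|
| 1.33 | 8.0 |
| 2.50 | 17.0 |
| 4.00 | 19.5 |
| 5.00 | 20.2 |
| 6.00 | 19.4 |
| 8.00 | 15.7 |

(each reading ± 0.5 percentage points)

- in the second phase: reagent in the second phase; everything else is in the first
- charges count per volume of the first phase; a concentration in a rate is the amount of a species over the volume of its own phase; every rate counts per litre of the first phase
- the numbers in the tables scatter by 0.5 percentage points (one standard deviation)
- candidate steps: reagent in the reaction phase <-> reagent in the second phase; starting material + reagent in the reaction phase <-> target; reagent in the reaction phase + target -> over-reacted product; starting material + protic impurity -> quenched substrate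
- the earlier runs hold the two phases in the same ratio of volumes as the flask asked about

- epsilon: doubling the amount of reagent in the second phase, all else as stated
- gamma: doubling the transfer coefficient of the reagent in the second phase, all else as stated

* amount of target at 12 h, in percent of the starting material charged
* the change that raises the amount of target at 12 h, in percent of the starting material charged most ("none" if none brings more than 2 percentage points) (epsilon / gamma / none)
* amount of target at 12 h, in percent of the starting material charged, after gamma

The amber run peaks in target at P_pk = 20.2%, near t_pk = 5.00 h. The ochre run, with the flask's impurity, reads 6.0% at 60.0 min, and the amber run reads 8.0% at 1.33 h, the same slope within the scatter, so I carry this peak, as read, to the flask.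

Target is the intermediate of consecutive reactions. I freeze its making and its loss at one common rate, 1/t_pk, which gives P ≈ P_pk θ exp(1 − θ). For the flask θ = 2.40, the time of reading over the time of the peak. The flask therefore stands past its peak, and I reckon 12.0%.

One number is not quite enough: on the amber run the same curve gives 11.2% at 1.33 h against 8.0% read, and 17.7% at 8.00 h against 15.7% read. I expect epsilon and gamma each to bring the peak forward and so raise θ, which past the peak lowers this curve, so I name none.

The forecast says 11%, none and 10.5%: “Faster transfer reaches the same stoichiometric end, so it gives about the same value”.

The flask gives 12.7%, none and 11.3%; epsilon moves it by −5.8 percentage points, gamma by −1.4 points.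

    reagent in the reaction phase ⇌ reagent in the second phase, rate k1*([reagent in the reaction phase] - [reagent in the second phase]/K1) per volume of the first phase (partition coefficient = 0.580, kL = 4.70 × 10⁻⁵ s⁻¹)
    starting material + reagent in the reaction phase ⇌ target (K = 0.920 M⁻¹, k = 1.40 × 10⁻⁴ M⁻¹ s⁻¹)
    reagent in the reaction phase + target → over-reacted product (k = 1.30 × 10⁻⁴ M⁻¹ s⁻¹)
    starting material + protic impurity → quenched substrate (k = 2.20 × 10⁻⁴ M⁻¹ s⁻¹)

At θ = 2.40, the over-reaction together with the way back holds the flask's target down: without the first it holds 37.2%, without the second 32.8%. The flask left until 3.0 h has θ = 0.600, so I reckon 18.1%; it gives 18.4%.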